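## Retrosynthetic overview

1. The three O–S bonds (O3, O5, O4') are made together on 3'-O-benzylrhamnetin, the flavonol in which only these three hydroxyls are free. O3' is unmasked last.
2. Key disconnection: ring C (O1–C2–C3–C4–C4a–C8a) comes from oxidative ring expansion of a (Z)-aurone. The furanone O1–C bond breaks, O1–C2 forms, and the epoxide oxygen becomes the C3–O bond.
3. Feature used: O4' of ring B is para to C1' and so conjugated with C2, which can become the methine of a p-quinone methide. O1 and O5 are the two equivalent ortho oxygens of ring A (at C8a and C5, flanking C4a), so reclosure has one outcome. The C5 oxygen peri to C4=O normally diverts chalcone oxidations to aurones, and here that bias is put to use.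
4. The aurone comes from aldol condensation of 4-hydroxy-6-methoxybenzofuran-3(2H)-one with 3-benzyloxy-4-hydroxybenzaldehyde. The exocyclic C=C formed here later becomes C2–C3.
5. Ring order: rings A and B and the furanone are bought. The furanone is opened and ring C closed in the key step, and no further ring is formed.

Key step: step 3

Assumption: the target has no stereocentre and no stereogenic double bond, so it is achiral and no enantiomer question arises; it is delivered as the free tris(hydrogen sulfate) of the SMILES, made from its ammonium salt by cold proton exchange.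

## Route

Step 1
Reactants: 1 4,6-dihydroxybenzofuran-3(2H)-one
Product: 2 4-hydroxy-6-methoxybenzofuran-3(2H)-one
Conditions: Me2SO4 (1.05 equiv), K2CO3 (1.1 equiv), acetone, reflux
Reagents that add atoms: dimethyl sulfate, COS(=O)(=O)OC
Why: Williamson-type O-methylation, in which O6–H (para to the acyl-bearing C3a) is the free and more acidic hydroxyl while O4–H is tied up in a hydrogen bond to C3=O, so one equivalent of the hard electrophile should alkylate O6 only.

Step 2
Reactants: 2 4-hydroxy-6-methoxybenzofuran-3(2H)-one; 3 3-(benzyloxy)-4-hydroxybenzaldehyde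
Product: 4 (Z)-4-acetoxy-2-[4-acetoxy-3-(benzyloxy)benzylidene]-6-methoxybenzofuran-3(2H)-one
Conditions: Ac2O (solvent), 130 °C; cool and crystallise
Reagents that add atoms: acetic anhydride, CC(=O)OC(C)=O
Why: Aldol (Knoevenagel-type) condensation of the acidic C2 methylene of a benzofuranone with an aryl aldehyde in hot acetic anhydride is the classical aurone synthesis and acetylates both phenols in the same pot; the Z-alkene (aryl cis to O1, away from C3=O) is the thermodynamic isomer and no stereocentre is formed.

Step 3
Reactants: 4 (Z)-4-acetoxy-2-[4-acetoxy-3-(benzyloxy)benzylidene]-6-methoxybenzofuran-3(2H)-one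
Product: 7 3'-O-benzylrhamnetin [2-(3-benzyloxy-4-hydroxyphenyl)-3,5-dihydroxy-7-methoxy-4H-chromen-4-one], via spiro-epoxide 5 (not isolated), via quinone methide diketone 6 (not isolated)
Conditions: (i) DMDO (1.3 equiv, in acetone), CH2Cl2, 0 °C, dark, then evaporate cold; (ii) K2CO3 (4 equiv), degassed MeOH–THF, Ar, 0 °C to rt; 1 M HCl to pH 3
Reagents that add atoms: dimethyldioxirane, CC1(C)OO1
Why: Proposed new method: DMDO transfers oxygen to the exocyclic C=C bond of the aurone (a known epoxidation of aurones) to give racemic spiro-epoxide 5, whose two stereocentres are set syn from the Z-alkene and are both erased later in the same flask, so they need no control. Methanolysis of the 4'-acetate frees a phenoxide para to the benzylic epoxide carbon, which pushes that C–O bond open to a p-quinone methide, and the resulting hemiketal alkoxide expels the ring A phenoxide O1 to give the open 1,2-diketone 6. Either of the two equivalent ortho phenoxides of the now symmetric 2,6-dioxy-4-methoxyphenyl ring adds to the quinone methide methine in a 6-exo-trig oxa-1,6-addition that closes ring C, and tautomerisation of the 2-arylchromane-3,4-dione to the aromatic 3-hydroxypyran-4-one makes the sequence irreversible. The closest known reaction type is the Auwers synthesis, in which hydroxide opens an aurone dibromide to the same kind of 1,2-diketone, which recloses by O-alkylation at the benzylic carbon; base-induced quinone methide formation from 4-hydroxybenzylic leaving groups is also known. The step needs six-ring closure in preference to return to the five-ring hemiketal and to a cationic 1,2-acyl shift (towards a 3-aryl-4-hydroxycoumarin): the hemiketal and any methanol adduct of the quinone methide form reversibly while only the flavonol is a sink, and the basic, cation-free medium shuts off the acyl shift. The benzyl ether at O3' is inert, so exactly O3 (from the epoxide oxygen), O5 and O4' emerge as free hydroxyls.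

Step 4
Reactants: 7 3'-O-benzylrhamnetin
Product: 8 3'-O-benzylrhamnetin 3,5,4'-tris(2,2,2-trichloroethyl sulfate)
Conditions: Cl3CCH2OSO2Cl (4.5 equiv), Et3N (5 equiv), DMAP (cat.), THF, 0 °C to rt
Reagents that add atoms: 2,2,2-trichloroethyl chlorosulfate, ClS(=O)(=O)OCC(Cl)(Cl)Cl
Why: Sulfurylation of phenolic and enolic hydroxyls with a chlorosulfate ester (protected-sulfate method): the reagent behaves like a sulfonyl chloride, a class known to derivatise even the chelated 5-OH of flavones; no site selectivity is needed because O3' is benzylated, and the neutral triester can be purified on silica.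

Step 5
Reactants: 8 3'-O-benzylrhamnetin 3,5,4'-tris(2,2,2-trichloroethyl sulfate)
Product: 10 rhamnetin 3,5,4'-tri-O-sulfate (free acid), via triammonium salt 9 (not isolated)
Conditions: 10% Pd/C, HCO2NH4 (excess), MeOH, rt; filter; Dowex 50WX8 (H+ form), H2O, 0 °C; freeze-dry
Reagents that add atoms: none
Why: Catalytic transfer hydrogenolysis, in which Pd/formate effects the known reductive fragmentation of trichloroethyl sulfate esters to sulfate monoanions and also cleaves the aryl benzyl ether, both under near-neutral conditions that aryl sulfates and the tetrasubstituted C2=C3 bond tolerate; cold cation exchange then gives the free acid.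

## Compound list

1 | 4,6-dihydroxybenzofuran-3(2H)-one | O=C1COc2cc(O)cc(O)c12 | starting material
2 | 4-hydroxy-6-methoxybenzofuran-3(2H)-one | O=C1COc2cc(OC)cc(O)c12 | intermediate
3 | 3-(benzyloxy)-4-hydroxybenzaldehyde | O=Cc1ccc(O)c(OCc2ccccc2)c1 | starting material
4 | (Z)-4-acetoxy-2-[4-acetoxy-3-(benzyloxy)benzylidene]-6-methoxybenzofuran-3(2H)-one | COc1cc(OC(C)=O)c2C(=O)/C(=C/c3ccc(OC(C)=O)c(OCc4ccccc4)c3)Oc2c1 | intermediate
5 | rac-spiro[benzofuran-2,2'-oxiran]-3-one derived from 4, aryl cis to O1 on the oxirane (one enantiomer drawn) | COc1cc(OC(C)=O)c2C(=O)[C@@]3(Oc2c1)O[C@@H]3c4ccc(OC(C)=O)c(OCc5ccccc5)c4 | intermediate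
6 | 1-(2,6-dihydroxy-4-methoxyphenyl)-3-[3-(benzyloxy)-4-oxocyclohexa-2,5-dien-1-ylidene]propane-1,2-dione (transient, present as its phenoxide, exocyclic geometry not defined) | COc1cc(O)c(C(=O)C(=O)C=C2C=CC(=O)C(OCc3ccccc3)=C2)c(O)c1 | intermediate
7 | 3'-O-benzylrhamnetin | COc1cc(O)c2c(=O)c(O)c(-c3ccc(O)c(OCc4ccccc4)c3)oc2c1 | intermediate
8 | 3'-O-benzylrhamnetin 3,5,4'-tris(2,2,2-trichloroethyl sulfate) | COc1cc(OS(=O)(=O)OCC(Cl)(Cl)Cl)c2c(=O)c(OS(=O)(=O)OCC(Cl)(Cl)Cl)c(-c3ccc(OS(=O)(=O)OCC(Cl)(Cl)Cl)c(OCc4ccccc4)c3)oc2c1 | intermediate
9 | rhamnetin 3,5,4'-tri-O-sulfate triammonium salt | COc1cc(OS(=O)(=O)[O-])c2c(=O)c(OS(=O)(=O)[O-])c(-c3ccc(OS(=O)(=O)[O-])c(O)c3)oc2c1.[NH4+].[NH4+].[NH4+] | intermediate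
10 | rhamnetin 3,5,4'-tri-O-sulfate | COc1cc(OS(=O)(=O)O)c2c(=O)c(OS(=O)(=O)O)c(-c3ccc(OS(=O)(=O)O)c(O)c3)oc2c1 | target

## Step count and risks

Total step count: 5. Longest linear sequence: 5 (1 → 2 → 4 → 7 → 8 → 10).

**Step 3 (key step, proposed new method).**
- What may go wrong: the epoxide could ionise early at the benzylic carbon and undergo 1,2-acyl migration. Methanol could capture the quinone methide without return. The open diketone could undergo a benzilic-type contraction. In each case the six-membered ring does not close.
- Fallback: the oxygen-transfer and quinone methide relay is given up for the halogen-based Auwers synthesis, which is known chemistry. Setting out from 4, addition of bromine (1 equiv, CHCl3, 0 °C) across the exocyclic double bond should give the anti-dibromide rac-4-acetoxy-2-{[4-acetoxy-3-(benzyloxy)phenyl]bromomethyl}-2-bromo-6-methoxybenzofuran-3(2H)-one F1. Aqueous-ethanolic KOH should then cleave the acetates, replace the C2 bromide by hydroxide, open the hemiketal and reclose by O-alkylation at the benzylic carbon. Acidification brings the material back to the route at 7.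

**Step 4.**
- What may go wrong: sulfurylation at the chelated O5–H could stay incomplete, or nucleophiles in the mixture could cleave the enol sulfate diester at O3.
- Fallback: the protected-diester approach is replaced by direct sulfur trioxide sulfation to the monoester salts. Setting out from 7, SO3·NEt3 (large excess) with Et3N in MeCN at 100 °C (sealed vessel, microwave heating) should give 3'-O-benzylrhamnetin 3,5,4'-tri-O-sulfate tris(triethylammonium) salt F2. Hydrogenolysis (H2, Pd/C, MeOH) should give rhamnetin 3,5,4'-tri-O-sulfate tris(triethylammonium) salt F3. Cold exchange on the H+ resin comes back to the route at 10.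

**Step 5.**
- What may go wrong: chloride or the chlorinated olefin could poison the catalyst, so that the benzyl ether persists. The C2=C3 bond could become saturated. Acid could hydrolyse a sulfate during the proton exchange.
- Fallback: the two unmaskings are separated and palladium is avoided. Setting out from 8, BCl3 with pentamethylbenzene (CH2Cl2, −78 °C) should remove only the benzyl ether and give rhamnetin 3,5,4'-tris(2,2,2-trichloroethyl sulfate) F4. Zinc dust with HCO2NH4 in MeOH should then fragment the three trichloroethyl esters by dissolving-metal reduction and come back to the route at 9, which can be stored as the salt and exchanged to 10 just before use.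

## Further compounds

F1 | step 3 | rac-4-acetoxy-2-{[4-acetoxy-3-(benzyloxy)phenyl]bromomethyl}-2-bromo-6-methoxybenzofuran-3(2H)-one (anti adduct, one enantiomer drawn) | COc1cc(OC(C)=O)c2C(=O)[C@](Br)(Oc2c1)[C@@H](Br)c3ccc(OC(C)=O)c(OCc4ccccc4)c3
F2 | step 4 | 3'-O-benzylrhamnetin 3,5,4'-tri-O-sulfate tris(triethylammonium) salt | COc1cc(OS(=O)(=O)[O-])c2c(=O)c(OS(=O)(=O)[O-])c(-c3ccc(OS(=O)(=O)[O-])c(OCc4ccccc4)c3)oc2c1.CC[NH+](CC)CC.CC[NH+](CC)CC.CC[NH+](CC)CC
F3 | step 4 | rhamnetin 3,5,4'-tri-O-sulfate tris(triethylammonium) salt | COc1cc(OS(=O)(=O)[O-])c2c(=O)c(OS(=O)(=O)[O-])c(-c3ccc(OS(=O)(=O)[O-])c(O)c3)oc2c1.CC[NH+](CC)CC.CC[NH+](CC)CC.CC[NH+](CC)CC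
F4 | step 5 | rhamnetin 3,5,4'-tris(2,2,2-trichloroethyl sulfate) | COc1cc(OS(=O)(=O)OCC(Cl)(Cl)Cl)c2c(=O)c(OS(=O)(=O)OCC(Cl)(Cl)Cl)c(-c3ccc(OS(=O)(=O)OCC(Cl)(Cl)Cl)c(O)c3)oc2c1
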